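The hardest feature: only the C5 residue on C8 (ring A) is oxygenated. It carries a transposed alkene and an (R)-carbinol at C2''. That centre lies six bonds from the base-labile (S)-C2 of ring C, so oxidising a prenyl group would need site control, and neither centre can steer the other.
Enabling feature: the array C8(sp2, ring A)–C1''H2–C2''H(O)–C3''(=C4''H2)CH3 is read as aryl electrophile + vinylboron + migrating isopropenyl group, not as an oxidised prenyl group. C8, between O1 and O7, is the ring-A carbon expected to take up iodine.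
Cuts: (i) C2–C1' (ring C to ring B); (ii) C8–C1'' and C2''–C3'' together, with C2''–O derived from C–B; (iii) the two aryl–prenyl bonds at C3' and C5'.
Forward: rings A and C are bought as 7-hydroxychromone, and C8 iodination, silylation and a three-component conjunctive coupling/oxidation build the whole side chain. Ring B comes from 4-bromophenol (twofold iodination, twofold prenyl Stille coupling, borylation). A Rh 1,4-addition joins ring B to C2 and saturates ring C, and fluoride then frees the phenols.
Stereochemistry: C2'' comes from the Pd/MandyPhos-controlled 1,2-metallate shift (retentive C–B oxidation) and C2 from Rh/chiral-diene face selection. The two controls are independent, and C2 is set in the penultimate step and afterwards meets only slightly acidic fluoride.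
Key step: step 3

Remark: flavanone numbering is used (O1, C2–C4, C4a, C5–C8, C8a; ring B primed; C8 side chain doubly primed). The antipode of each chiral ligand is assigned by analogy with simple substrates, and both antipodes are commercial.

Step 1
Reactants: 1 7-hydroxy-4H-chromen-4-one
Product: 2 7-hydroxy-8-iodo-4H-chromen-4-one
Conditions: I2 (0.4 equiv), HIO3 (0.2 equiv), EtOH/H2O, 35 °C
Reagents that add atoms: iodine, II; iodic acid, O=I(=O)O
Why: Electrophilic aromatic iodination should go to C8, which is ortho to 7-OH and flanked by O1 and is the most nucleophilic ring-A carbon of 7-hydroxychromones (the same site as in their Mannich, Duff and Claisen chemistry), while the oxidant recycles iodide.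

Step 2
Reactants: 2 7-hydroxy-8-iodo-4H-chromen-4-one
Product: 3 8-iodo-7-(triisopropylsilyloxy)-4H-chromen-4-one
Conditions: TIPSCl, imidazole, DMF, rt
Reagents that add atoms: triisopropylsilyl chloride, CC(C)[Si](Cl)(C(C)C)C(C)C
Why: Standard phenol silylation, with TIPS chosen because it resists mildly basic aqueous media and O-to-O migration better than smaller silyl groups and still leaves with fluoride at the end.

Step 3
Reactants: 3 8-iodo-7-(triisopropylsilyloxy)-4H-chromen-4-one; 4 vinylboronic acid pinacol ester (1.3 equiv); 5 isopropenylmagnesium bromide (1.2 equiv)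
Product: 8 (R)-8-(2-hydroxy-3-methylbut-3-en-1-yl)-7-(triisopropylsilyloxy)-4H-chromen-4-one, via sodium isopropenyl(vinyl)(pinacolato)borate 6 (not isolated), via (R)-allylic pinacol boronate 7 (not isolated)
Conditions: 4, 5, THF, 0 °C to rt, NaOTf (2 equiv); then 3, Pd(OAc)2 (3 mol %), (Sp,Sp)-MandyPhos (3.6 mol %), THF/DMSO, 45 °C; aqueous wash; then 30% H2O2, pH 7 phosphate buffer, THF, 0 °C to rt
Reagents that add atoms: hydrogen peroxide, OO
Why: Enantioselective Pd-catalysed conjunctive cross-coupling: Pd(0) inserts into the C8–I bond of 3, the cationic aryl–Pd(II) (halide taken up by NaOTf) binds the unsubstituted vinyl group of borate 6, this triggers an anti 1,2-metallate shift of the isopropenyl group from boron to the α-carbon (C2''–C3'' bond), and reductive elimination from the resulting Pd–C1''H2 species forms C8–C1''. The closest known reaction type is this same coupling of vinyl(alkenyl)borates with aryl electrophiles to α-chiral allylic boronic esters, followed by stereoretentive C–B oxidation. No ring is closed in this step. C2'' is the only new stereocentre; it is fixed in the metallate shift by the vinyl face that the C2-symmetric ferrocenyl bisphosphine lets Pd bind, and since B and O occupy the same position (R)-7 should give (R)-8. The step needs alkene selectivity (Pd takes the less substituted vinyl, the more substituted isopropenyl migrates), conjunctive coupling rather than direct alkenyl transfer (wide-bite-angle ligand, halide-poor medium) and site selectivity (C8–I is the only carbon–halogen bond, and the electron-poor C2=C3 bond of ring C cannot compete with an anionic borate for cationic Pd). Peroxide at pH 7 is chosen because the pyrone ring and the aryl silyl ether would not stand alkaline peroxide.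

Step 4
Reactants: 9 4-bromophenol
Product: 11 4-bromo-2,6-diiodophenol, via 4-bromo-2-iodophenol 10 (not isolated)
Conditions: I2 (0.8 equiv), HIO3 (0.4 equiv), EtOH/H2O, 40 °C
Reagents that add atoms: iodine, II; iodic acid, O=I(=O)O
Why: Electrophilic aromatic iodination of a phenol whose para position is blocked by bromine should fill both ortho positions and so provide two C–I bonds that react before the C–Br bond.

Step 5
Reactants: 11 4-bromo-2,6-diiodophenol
Product: 12 (4-bromo-2,6-diiodophenoxy)(tert-butyl)dimethylsilane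
Conditions: TBSOTf, 2,6-lutidine, CH2Cl2, 0 °C to rt
Reagents that add atoms: tert-butyldimethylsilyl triflate, CC(C)(C)[Si](C)(C)OS(=O)(=O)C(F)(F)F
Why: Silylation of a hindered, acidic phenol with the reactive silyl triflate masks the phenol for the Pd, Li and Rh steps and can be removed together with the TIPS group.

Step 6
Reactants: 12 (4-bromo-2,6-diiodophenoxy)(tert-butyl)dimethylsilane; 13 tributyl(3-methylbut-2-en-1-yl)stannane (2.3 equiv)
Product: 15 [4-bromo-2,6-bis(3-methylbut-2-en-1-yl)phenoxy](tert-butyl)dimethylsilane, via monoprenylated aryl iodide 14 (not isolated)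
Conditions: Pd2(dba)3 (2.5 mol %), P(2-furyl)3 (10 mol %), dioxane, 70 °C
Reagents that add atoms: none
Why: In this twofold Stille coupling, oxidative addition should discriminate C–I from C–Br and the prenylstannane should couple at its unsubstituted terminus, so that two linear prenyl groups arise ortho to the oxygen of ring B.

Step 7
Reactants: 15 [4-bromo-2,6-bis(3-methylbut-2-en-1-yl)phenoxy](tert-butyl)dimethylsilane
Product: 18 [4-(tert-butyldimethylsilyloxy)-3,5-bis(3-methylbut-2-en-1-yl)phenyl]boronic acid, via aryllithium 16 (not isolated), via lithium aryl(triisopropoxy)borate 17 (not isolated)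
Conditions: B(OiPr)3, n-BuLi, THF/toluene, −78 °C (in situ quench); then 1 M HCl, 0 °C
Reagents that add atoms: triisopropyl borate, CC(C)OB(OC(C)C)OC(C)C; water, O
Why: Bromine–lithium exchange with in situ borate trapping should outrun deprotonation of the ArCH2CH= positions at −78 °C, and the para relation of lithium to the silyloxy group excludes retro-Brook silyl migration.

Step 8
Reactants: 8 (R)-8-(2-hydroxy-3-methylbut-3-en-1-yl)-7-(triisopropylsilyloxy)-4H-chromen-4-one; 18 [4-(tert-butyldimethylsilyloxy)-3,5-bis(3-methylbut-2-en-1-yl)phenyl]boronic acid (2 equiv)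
Product: 19 (2S)-2-[4-(tert-butyldimethylsilyloxy)-3,5-bis(3-methylbut-2-en-1-yl)phenyl]-8-[(2R)-2-hydroxy-3-methylbut-3-en-1-yl]-7-(triisopropylsilyloxy)chroman-4-one
Conditions: [RhCl(C2H4)2]2 (2.5 mol %), (S,S)-Ph-bod* (5.5 mol %), aq. KOH (10 mol %), dioxane/H2O 10:1, 40 °C
Reagents that add atoms: none
Why: In this Rh(I)-catalysed asymmetric 1,4-addition of an arylboronic acid to a chromone (Hayashi–Miyaura reaction), the aryl–Rh species should add to C2 from the face left open by the C2-symmetric diene, which sets C2 as S independently of the remote C2'' centre, and water protonates the Rh enolate in a nearly neutral protic medium that tolerates the free alcohol and the isolated alkenes.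

Step 9
Reactants: 19 (2S)-2-[4-(tert-butyldimethylsilyloxy)-3,5-bis(3-methylbut-2-en-1-yl)phenyl]-8-[(2R)-2-hydroxy-3-methylbut-3-en-1-yl]-7-(triisopropylsilyloxy)chroman-4-one
Product: 21 (2S)-7-hydroxy-2-[4-hydroxy-3,5-bis(3-methylbut-2-en-1-yl)phenyl]-8-[(2R)-2-hydroxy-3-methylbut-3-en-1-yl]chroman-4-one (target), via 4'-O-TBS flavanone 20 (not isolated)
Conditions: Et3N·3HF, THF, rt
Reagents that add atoms: none
Why: Fluoride-driven cleavage of both aryl silyl ethers (the more electrophilic 7-O-silyl group is expected to leave first) takes place in a slightly acidic medium in which no phenoxide builds up, so neither retro-oxa-Michael epimerisation at C2 nor acid cyclisation of the ortho-prenylphenol units is expected.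

Compound list
1 | 7-hydroxy-4H-chromen-4-one | O=C1C=COc2cc(O)ccc12 | starting material
2 | 7-hydroxy-8-iodo-4H-chromen-4-one | O=C1C=COc2c(I)c(O)ccc12 | intermediate
3 | 8-iodo-7-(triisopropylsilyloxy)-4H-chromen-4-one | O=C1C=COc2c(I)c(O[Si](C(C)C)(C(C)C)C(C)C)ccc12 | intermediate
4 | vinylboronic acid pinacol ester | C=CB1OC(C)(C)C(C)(C)O1 | starting material
5 | isopropenylmagnesium bromide | C=C(C)[Mg]Br | starting material
6 | sodium isopropenyl(vinyl)(pinacolato)borate | [Na+].C=C[B-]1(C(C)=C)OC(C)(C)C(C)(C)O1 | intermediate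
7 | (R)-8-[3-methyl-2-(4,4,5,5-tetramethyl-1,3,2-dioxaborolan-2-yl)but-3-en-1-yl]-7-(triisopropylsilyloxy)-4H-chromen-4-one | C=C(C)[C@H](B3OC(C)(C)C(C)(C)O3)Cc1c(O[Si](C(C)C)(C(C)C)C(C)C)ccc2c1OC=CC2=O | intermediate
8 | (R)-8-(2-hydroxy-3-methylbut-3-en-1-yl)-7-(triisopropylsilyloxy)-4H-chromen-4-one | C=C(C)[C@H](O)Cc1c(O[Si](C(C)C)(C(C)C)C(C)C)ccc2c1OC=CC2=O | intermediate
9 | 4-bromophenol | Oc1ccc(Br)cc1 | starting material
10 | 4-bromo-2-iodophenol | Oc1ccc(Br)cc1I | intermediate
11 | 4-bromo-2,6-diiodophenol | Oc1c(I)cc(Br)cc1I | intermediate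
12 | (4-bromo-2,6-diiodophenoxy)(tert-butyl)dimethylsilane | CC(C)(C)[Si](C)(C)Oc1c(I)cc(Br)cc1I | intermediate
13 | tributyl(3-methylbut-2-en-1-yl)stannane | CCCC[Sn](CCCC)(CCCC)CC=C(C)C | starting material
14 | [4-bromo-2-iodo-6-(3-methylbut-2-en-1-yl)phenoxy](tert-butyl)dimethylsilane | CC(C)=CCc1cc(Br)cc(I)c1O[Si](C)(C)C(C)(C)C | intermediate
15 | [4-bromo-2,6-bis(3-methylbut-2-en-1-yl)phenoxy](tert-butyl)dimethylsilane | CC(C)=CCc1cc(Br)cc(CC=C(C)C)c1O[Si](C)(C)C(C)(C)C | intermediate
16 | [4-(tert-butyldimethylsilyloxy)-3,5-bis(3-methylbut-2-en-1-yl)phenyl]lithium | [Li]c1cc(CC=C(C)C)c(O[Si](C)(C)C(C)(C)C)c(CC=C(C)C)c1 | intermediate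
17 | lithium [4-(tert-butyldimethylsilyloxy)-3,5-bis(3-methylbut-2-en-1-yl)phenyl]triisopropoxyborate | [Li+].CC(C)O[B-](OC(C)C)(OC(C)C)c1cc(CC=C(C)C)c(O[Si](C)(C)C(C)(C)C)c(CC=C(C)C)c1 | intermediate
18 | [4-(tert-butyldimethylsilyloxy)-3,5-bis(3-methylbut-2-en-1-yl)phenyl]boronic acid | OB(O)c1cc(CC=C(C)C)c(O[Si](C)(C)C(C)(C)C)c(CC=C(C)C)c1 | intermediate
19 | (2S)-2-[4-(tert-butyldimethylsilyloxy)-3,5-bis(3-methylbut-2-en-1-yl)phenyl]-8-[(2R)-2-hydroxy-3-methylbut-3-en-1-yl]-7-(triisopropylsilyloxy)chroman-4-one | C=C(C)[C@H](O)Cc1c(O[Si](C(C)C)(C(C)C)C(C)C)ccc2c1O[C@H](c1cc(CC=C(C)C)c(O[Si](C)(C)C(C)(C)C)c(CC=C(C)C)c1)CC2=O | intermediate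
20 | (2S)-2-[4-(tert-butyldimethylsilyloxy)-3,5-bis(3-methylbut-2-en-1-yl)phenyl]-7-hydroxy-8-[(2R)-2-hydroxy-3-methylbut-3-en-1-yl]chroman-4-one | C=C(C)[C@H](O)Cc1c(O)ccc2c1O[C@H](c1cc(CC=C(C)C)c(O[Si](C)(C)C(C)(C)C)c(CC=C(C)C)c1)CC2=O | intermediate
21 | (2S)-7-hydroxy-2-[4-hydroxy-3,5-bis(3-methylbut-2-en-1-yl)phenyl]-8-[(2R)-2-hydroxy-3-methylbut-3-en-1-yl]chroman-4-one | C=C(C)[C@H](O)Cc1c(O)ccc2c1O[C@H](c1cc(CC=C(C)C)c(O)c(CC=C(C)C)c1)CC2=O | target

Total step count: 9.
Longest linear sequence: 6 steps (9 to 21 through steps 4–9). The chromone branch counts 5 steps (1, 2, 3, 8, 9).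

Steps most likely to fail

**Step 3.** The aryl–Pd centre is flanked by O1 and the 7-silyloxy group. Binding of the vinyl group and the metallate shift may therefore become slow. Direct alkenyl transfer from boron, or reduction of the C–I bond, could then take over, and face selection could erode.
Fallback, from 3: Stille coupling with 13 should give 8-(3-methylbut-2-en-1-yl)-7-(triisopropylsilyloxy)-4H-chromen-4-one F1. Ring B is not yet present, so this is the only trisubstituted alkene in the molecule. Shi epoxidation (D-fructose-derived ketone, Oxone, buffered MeCN/dimethoxymethane/H2O, 0 °C) should then give the (R)-epoxide F2. Aluminium isopropoxide in hot toluene isomerises the epoxide by syn elimination towards a methyl group and leaves the C2''–O bond untouched. This comes back to the route at 8.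

**Step 8.** Carborhodation of the electron-rich 7-silyloxychromone may be slow, so that protodeboronation consumes the boronic acid. β-Aryloxide elimination from the Rh enolate may erode the C2 configuration, and a second (1,2-) addition to the new ketone may occur.
Fallback, from 8 and 18: the union is run with achiral [Rh(OH)(cod)]2, which should give 19 together with its (2R)-epimer F3. A Noyori–Ikariya transfer hydrogenation is then used as a kinetic resolution (Ru–TsDPEN antipode matched to the 2R ketone, HCO2H/Et3N). It should reduce only F3 to the cis-(2R,4R)-flavan-4-ol F4, which differs enough in polarity to be removed. Unreacted 19 re-enters the route at 19.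

**Step 6.** Three processes may interfere: allyl transposition during transfer from tin (attack through the substituted terminus, giving reverse-prenyl groups), loss of the C–I/C–Br discrimination, and cleavage of the electron-poor aryl silyl ether.
Fallback, from 9, with reversed polarity: the sodium phenoxide of 9 (NaH, toluene) is C-alkylated in the ortho position with prenyl bromide in two rounds. The sequence runs through 4-bromo-2-(3-methylbut-2-en-1-yl)phenol F5 to 4-bromo-2,6-bis(3-methylbut-2-en-1-yl)phenol F6. Silylation (TBSOTf, 2,6-lutidine) comes back to the route at 15, and steps 4 and 5 are then not needed.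

Further compounds
F1 | step 3 | 8-(3-methylbut-2-en-1-yl)-7-(triisopropylsilyloxy)-4H-chromen-4-one | CC(C)=CCc1c(O[Si](C(C)C)(C(C)C)C(C)C)ccc2c1OC=CC2=O
F2 | step 3 | 8-{[(2R)-3,3-dimethyloxiran-2-yl]methyl}-7-(triisopropylsilyloxy)-4H-chromen-4-one | CC1(C)O[C@@H]1Cc1c(O[Si](C(C)C)(C(C)C)C(C)C)ccc2c1OC=CC2=O
F3 | step 8 | (2R)-2-[4-(tert-butyldimethylsilyloxy)-3,5-bis(3-methylbut-2-en-1-yl)phenyl]-8-[(2R)-2-hydroxy-3-methylbut-3-en-1-yl]-7-(triisopropylsilyloxy)chroman-4-one | C=C(C)[C@H](O)Cc1c(O[Si](C(C)C)(C(C)C)C(C)C)ccc2c1O[C@@H](c1cc(CC=C(C)C)c(O[Si](C)(C)C(C)(C)C)c(CC=C(C)C)c1)CC2=O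
F4 | step 8 | (2R,4R)-2-[4-(tert-butyldimethylsilyloxy)-3,5-bis(3-methylbut-2-en-1-yl)phenyl]-8-[(2R)-2-hydroxy-3-methylbut-3-en-1-yl]-7-(triisopropylsilyloxy)chroman-4-ol | C=C(C)[C@H](O)Cc1c(O[Si](C(C)C)(C(C)C)C(C)C)ccc2c1O[C@@H](c1cc(CC=C(C)C)c(O[Si](C)(C)C(C)(C)C)c(CC=C(C)C)c1)C[C@H]2O
F5 | step 6 | 4-bromo-2-(3-methylbut-2-en-1-yl)phenol | CC(C)=CCc1cc(Br)ccc1O
F6 | step 6 | 4-bromo-2,6-bis(3-methylbut-2-en-1-yl)phenol | CC(C)=CCc1cc(Br)cc(CC=C(C)C)c1O
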